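**Retrosynthetic overview**

- The strategy rests on ring B: oxygen on C2' and C4' with the prenyl group on C3' between them is a 2-prenylcyclohexane-1,3-dione one oxidation level down, so ring B is built saturated and aromatized late (C1'–C6' numbered as in the isoflavone).
- Key disconnections: C1'–C6' (Michael) and C2'–C3' (Dieckmann), leading to chromone-3-acetate 7 (C1', C2') and vinyl ketone 12 (C3'–C6' plus the whole prenyl chain).
- 7 comes from phloroglucinol and succinic anhydride, with ring C closed by one-carbon insertion; 12 comes from sulcatone (C3', C4', C5', prenyl) with C6' added by a Mannich methylenation.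
- Ring order: ring A (purchased), ring C (step 4), carbocycle of ring B (step 7), aromatization of ring B (steps 8–9), then deprotection (steps 10–11).

Key step: step 7

Assumption: silylation of 14 is taken to give the dienol ether with C2'=C3' and C4'=C5' double bonds (15); the C1'=C2' isomer, if formed instead, is at the same oxidation level and should give the same arene 16 in step 9.

**Route**

Step 1
Reactants: 1 phloroglucinol (anhydrous); 2 succinic anhydride
Product: 3 4-oxo-4-(2,4,6-trihydroxyphenyl)butanoic acid
Conditions: AlCl3 (3.5 equiv), PhNO2, 23 → 60 °C; then ice, 2 M HCl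
Reagents that add atoms: none
Why: Friedel–Crafts acylation of a strongly activated arene whose three free positions are equivalent; the acyl group introduced deactivates the ring, so mono-succinoylation is expected.

Step 2
Reactants: 3 4-oxo-4-(2,4,6-trihydroxyphenyl)butanoic acid
Product: 4 methyl 4-oxo-4-(2,4,6-trihydroxyphenyl)butanoate
Conditions: MeOH, H2SO4 (cat.), reflux
Reagents that add atoms: methanol, CO
Why: Fischer esterification of the aliphatic acid; the phenols and the chelated aryl ketone are inert to these conditions.

Step 3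
Reactants: 4 methyl 4-oxo-4-(2,4,6-trihydroxyphenyl)butanoate
Product: 5 methyl 4-[2-hydroxy-4,6-bis(methoxymethoxy)phenyl]-4-oxobutanoate
Conditions: MOMCl (2.2 equiv), iPr2NEt (3 equiv), CH2Cl2, 0 → 23 °C
Reagents that add atoms: chloromethyl methyl ether, COCCl
Why: O-alkylation of phenols (Williamson type) that should stop at the bis-ether, because the last hydroxyl is held in a hydrogen bond to the ketone and reacts much more slowly, as is usual for 2,4,6-trihydroxyaryl ketones.

Step 4
Reactants: 5 methyl 4-[2-hydroxy-4,6-bis(methoxymethoxy)phenyl]-4-oxobutanoate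
Product: 7 methyl 2-[5,7-bis(methoxymethoxy)-4-oxochromen-3-yl]acetate, via enaminone 6 (not isolated)
Conditions: Me2NCH(OMe)2 (3 equiv), PhMe, 100 °C; then AcOH (2 equiv), 60 °C
Reagents that add atoms: N,N-dimethylformamide dimethyl acetal, COC(OC)N(C)C
Why: Enaminone condensation at the ketone α-CH2 (the only activated methylene) followed by addition of the free phenol and loss of dimethylamine closes ring C, the same chromone annulation that converts 2-hydroxydeoxybenzoins into isoflavones.

Step 5
Reactants: 8 6-methylhept-5-en-2-one (sulcatone)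
Product: 10 1-(dimethylamino)-7-methyloct-6-en-3-one, via lithium enolate 9 (not isolated)
Conditions: LiN(iPr)2 (1.05 equiv), THF, −78 °C; then [CH2=NMe2]I (1.2 equiv), −78 → 23 °C
Reagents that add atoms: dimethyl(methylidene)ammonium iodide, C=[N+](C)C.[I-]
Why: Kinetic deprotonation of the methyl ketone on the methyl side followed by a Mannich reaction with the preformed iminium salt; any regioisomeric base from the methylene-side enolate is removed by acid–base extraction and distillation.

Step 6
Reactants: 10 1-(dimethylamino)-7-methyloct-6-en-3-one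
Product: 12 7-methylocta-1,6-dien-3-one, via methiodide 11 (not isolated)
Conditions: MeI, Et2O, 23 °C; then NaHCO3 (aq), CH2Cl2, 23 °C (trace BHT, used at once)
Reagents that add atoms: none
Why: N-Quaternization turns the amine into a leaving group and mild base triggers E1cB (Hofmann-type) elimination of the β-ammonium ketone, the standard release of a vinyl ketone from its Mannich base.

Step 7
Reactants: 7 methyl 2-[5,7-bis(methoxymethoxy)-4-oxochromen-3-yl]acetate; 12 7-methylocta-1,6-dien-3-one
Product: 14 3-[4-hydroxy-3-(3-methylbut-2-enyl)-2-oxocyclohex-3-en-1-yl]-5,7-bis(methoxymethoxy)chromen-4-one (racemic; enol form of the 1,3-dione), via Michael adduct 13 (not isolated)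
Conditions: KOtBu (1.2 equiv), THF/tBuOH 10:1, −40 °C, slow addition of 12 (1.1 equiv); → 23 °C; then cold 1 M HCl to pH 4
Reagents that add atoms: none
Why: KOtBu deprotonates the CH2 between chromone C3 and the ester (C1'), this enolate adds to the unsubstituted terminus of 12 (bond C1'–C6') to give 13, and after proton transfer the ketone α-carbon C3' attacks the ester carbonyl (bond C2'–C3') with loss of methoxide. The sequence is a Michael addition–Dieckmann (intramolecular Claisen) condensation, the known way from arylacetic esters and vinyl ketones to 4-substituted cyclohexane-1,3-diones. The one ring formed, the six-membered carbocycle of ring B, closes in the 6-exo-trig mode. The only new stereocentre, C1', is not controlled: it forms racemic, stays enolizable and is erased on aromatization. Regiochemistry is fixed by the carbon skeleton, since the other ketone enolate (C5') could reach the ester only through a four-membered transition state, so C3' alone closes and the prenyl chain ends up between the two carbonyl groups. The closure is pulled forward by deprotonation of the 2-alkyl-1,3-dione, which uses up the base, so little free alkoxide remains to attack chromone C2, and slow addition of 12 at low temperature should hold back a second Michael addition at C1'.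

Step 8
Reactants: 14 3-[4-hydroxy-3-(3-methylbut-2-enyl)-2-oxocyclohex-3-en-1-yl]-5,7-bis(methoxymethoxy)chromen-4-one
Product: 15 3-[2,4-bis(tert-butyldimethylsilyloxy)-3-(3-methylbut-2-enyl)cyclohexa-2,4-dien-1-yl]-5,7-bis(methoxymethoxy)chromen-4-one (racemic)
Conditions: TBSOTf (2.5 equiv), Et3N (4 equiv), CH2Cl2, −78 → 0 °C; cold NaHCO3 (aq) work-up
Reagents that add atoms: tert-butyldimethylsilyl trifluoromethanesulfonate, CC(C)(C)[Si](C)(C)OS(=O)(=O)C(F)(F)F
Why: Soft enolization with silyl triflate and amine: O-silylation of the enol, then silylation of the remaining vinylogous-ester carbonyl and deprotonation, gives the bis-silyl dienol ether, and both ring oxygens leave the step protected.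

Step 9
Reactants: 15 3-[2,4-bis(tert-butyldimethylsilyloxy)-3-(3-methylbut-2-enyl)cyclohexa-2,4-dien-1-yl]-5,7-bis(methoxymethoxy)chromen-4-one
Product: 16 3-[2,4-bis(tert-butyldimethylsilyloxy)-3-(3-methylbut-2-enyl)phenyl]-5,7-bis(methoxymethoxy)chromen-4-one
Conditions: DDQ (1.05 equiv), 2,4,6-collidine (2 equiv), PhH, 0 → 23 °C
Reagents that add atoms: none
Why: DDQ dehydrogenation of a silyloxy cyclohexadiene: hydride abstraction from the allylic ring CH2 gives a cation stabilized by both silyloxy groups, and proton loss aromatizes ring B, while the silyl groups keep the phenols masked so that an ortho-prenylphenol is never exposed to the quinone.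

Step 10
Reactants: 16 3-[2,4-bis(tert-butyldimethylsilyloxy)-3-(3-methylbut-2-enyl)phenyl]-5,7-bis(methoxymethoxy)chromen-4-one
Product: 17 3-[2,4-dihydroxy-3-(3-methylbut-2-enyl)phenyl]-5,7-bis(methoxymethoxy)chromen-4-one
Conditions: Bu4NF (2.2 equiv), AcOH (2.2 equiv), THF, 0 °C
Reagents that add atoms: none
Why: Fluoride-mediated cleavage of the aryl silyl ethers, buffered with acetic acid so that the chromone and the methoxymethyl ethers are untouched.

Step 11
Reactants: 17 3-[2,4-dihydroxy-3-(3-methylbut-2-enyl)phenyl]-5,7-bis(methoxymethoxy)chromen-4-one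
Product: 18 licoisoflavone A, 3-[2,4-dihydroxy-3-(3-methylbut-2-enyl)phenyl]-5,7-dihydroxychromen-4-one
Conditions: 2 M HCl, MeOH/THF 3:1, 40 °C, stopped as soon as 17 is consumed
Reagents that add atoms: none
Why: Acid-catalysed acetal exchange with methanol removes both methoxymethyl ethers, a deprotection routinely used on prenylated flavonoids under dilute acid and short reaction time.

**Compound list**

1 | phloroglucinol (benzene-1,3,5-triol) | Oc1cc(O)cc(O)c1 | starting material
2 | succinic anhydride | O=C1CCC(=O)O1 | starting material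
3 | 4-oxo-4-(2,4,6-trihydroxyphenyl)butanoic acid | OC(=O)CCC(=O)c1c(O)cc(O)cc1O | intermediate
4 | methyl 4-oxo-4-(2,4,6-trihydroxyphenyl)butanoate | COC(=O)CCC(=O)c1c(O)cc(O)cc1O | intermediate
5 | methyl 4-[2-hydroxy-4,6-bis(methoxymethoxy)phenyl]-4-oxobutanoate | COC(=O)CCC(=O)c1c(O)cc(OCOC)cc1OCOC | intermediate
6 | methyl 3-[(dimethylamino)methylidene]-4-[2-hydroxy-4,6-bis(methoxymethoxy)phenyl]-4-oxobutanoate (enaminone, alkene geometry not defined) | COC(=O)CC(=CN(C)C)C(=O)c1c(O)cc(OCOC)cc1OCOC | intermediate
7 | methyl 2-[5,7-bis(methoxymethoxy)-4-oxochromen-3-yl]acetate | COC(=O)Cc1coc2cc(OCOC)cc(OCOC)c2c1=O | intermediate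
8 | 6-methylhept-5-en-2-one (sulcatone) | CC(=O)CCC=C(C)C | starting material
9 | lithium 6-methylhepta-1,5-dien-2-olate | [Li]OC(=C)CCC=C(C)C | intermediate
10 | 1-(dimethylamino)-7-methyloct-6-en-3-one | CN(C)CCC(=O)CCC=C(C)C | intermediate
11 | trimethyl(7-methyl-3-oxooct-6-enyl)azanium iodide | C[N+](C)(C)CCC(=O)CCC=C(C)C.[I-] | intermediate
12 | 7-methylocta-1,6-dien-3-one | C=CC(=O)CCC=C(C)C | intermediate
13 | methyl 2-[5,7-bis(methoxymethoxy)-4-oxochromen-3-yl]-9-methyl-5-oxodec-8-enoate (racemic) | COC(=O)C(CCC(=O)CCC=C(C)C)c1coc2cc(OCOC)cc(OCOC)c2c1=O | intermediate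
14 | 3-[4-hydroxy-3-(3-methylbut-2-enyl)-2-oxocyclohex-3-en-1-yl]-5,7-bis(methoxymethoxy)chromen-4-one (racemic, enol form) | O=C1C(c2coc3cc(OCOC)cc(OCOC)c3c2=O)CCC(O)=C1CC=C(C)C | intermediate
15 | 3-[2,4-bis(tert-butyldimethylsilyloxy)-3-(3-methylbut-2-enyl)cyclohexa-2,4-dien-1-yl]-5,7-bis(methoxymethoxy)chromen-4-one (racemic) | CC(C)=CCC1=C(O[Si](C)(C)C(C)(C)C)C(c2coc3cc(OCOC)cc(OCOC)c3c2=O)CC=C1O[Si](C)(C)C(C)(C)C | intermediate
16 | 3-[2,4-bis(tert-butyldimethylsilyloxy)-3-(3-methylbut-2-enyl)phenyl]-5,7-bis(methoxymethoxy)chromen-4-one | CC(C)=CCc1c(O[Si](C)(C)C(C)(C)C)ccc(-c2coc3cc(OCOC)cc(OCOC)c3c2=O)c1O[Si](C)(C)C(C)(C)C | intermediate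
17 | 3-[2,4-dihydroxy-3-(3-methylbut-2-enyl)phenyl]-5,7-bis(methoxymethoxy)chromen-4-one | CC(C)=CCc1c(O)ccc(-c2coc3cc(OCOC)cc(OCOC)c3c2=O)c1O | intermediate
18 | licoisoflavone A | CC(C)=CCc1c(O)ccc(-c2coc3cc(O)cc(O)c3c2=O)c1O | target

**Step count**

Total: 11 steps. Longest linear sequence: 9 steps (1, 2, 3, 4, 7, 8, 9, 10, 11, from phloroglucinol); the sulcatone branch contributes steps 5 and 6.

**Steps most likely to fail, with fallbacks**

1. Step 7. The vinyl ketone may polymerize under base or be consumed by a second conjugate addition at C1' before the ring closes, and alkoxide may open the pyranone at chromone C2. The fallback inverts the donor and acceptor roles (ketone enolate plus acrylate, the more common Michael–Claisen mode) and avoids the free vinyl ketone. Setting out from 7, α-methylenation with paraformaldehyde, K2CO3 and catalytic Bu4NI in toluene at 80 °C should give the acrylate methyl 2-[5,7-bis(methoxymethoxy)-4-oxochromen-3-yl]prop-2-enoate F1. The lithium enolate 9, made from 8 as in step 5, is added to F1 at −78 °C in a conjugate fashion. This gives the enolate of 13, where the fallback rejoins the route; KOtBu/tBuOH and warming then close 13 to 14 as in step 7.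

2. Step 9. The dienol ether may hydrolyse back to 14, or the quinone may go on to abstract hydride from the benzylic and allylic CH2 of the prenyl group of 16. The fallback replaces the hydride-abstraction oxidation by sulfinylation and thermal syn-elimination. Setting out from 14, the dianion (LiN(iPr)2, 2.1 equiv, THF, −78 °C) is treated with methyl benzenesulfinate to give the sulfoxide 3-[4-hydroxy-3-(3-methylbut-2-enyl)-2-oxo-5-(phenylsulfinyl)cyclohex-3-en-1-yl]-5,7-bis(methoxymethoxy)chromen-4-one F2. It is drawn as the C5' isomer; sulfinylation at C1' would converge on the same product. Warming F2 in toluene at 80 °C over CaCO3 should eliminate benzenesulfenic acid, and the resulting cyclohexenedione tautomerizes to the resorcinol, so the fallback rejoins the route at 17 and bypasses 15 and 16.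

3. Step 11. With the 2'- and 4'-hydroxyls free, acid may add one of them across the prenyl double bond (chroman formation) while the methoxymethyl ethers are cleaved. The fallback reverses the order of deprotection so that the acetals are removed under aprotic, buffered conditions while ring B is still silylated. Setting out from 16, TMSOTf and 2,2'-bipyridyl in CH2Cl2 at 0 °C should convert the two aryl methoxymethyl ethers into trimethylsilyl ethers, giving 3-[2,4-bis(tert-butyldimethylsilyloxy)-3-(3-methylbut-2-enyl)phenyl]-5,7-bis(trimethylsilyloxy)chromen-4-one F3. Water work-up hydrolyses F3 to 3-[2,4-bis(tert-butyldimethylsilyloxy)-3-(3-methylbut-2-enyl)phenyl]-5,7-dihydroxychromen-4-one F4. Bu4NF/AcOH in THF at 0 °C then removes the two silyl ethers of F4, so the fallback rejoins the route at 18.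

**Further compounds**

F1 | step 7 | methyl 2-[5,7-bis(methoxymethoxy)-4-oxochromen-3-yl]prop-2-enoate | C=C(C(=O)OC)c1coc2cc(OCOC)cc(OCOC)c2c1=O
F2 | step 9 | 3-[4-hydroxy-3-(3-methylbut-2-enyl)-2-oxo-5-(phenylsulfinyl)cyclohex-3-en-1-yl]-5,7-bis(methoxymethoxy)chromen-4-one (mixture of diastereomers) | O=C1C(c2coc3cc(OCOC)cc(OCOC)c3c2=O)CC(S(=O)c2ccccc2)C(O)=C1CC=C(C)C
F3 | step 11 | 3-[2,4-bis(tert-butyldimethylsilyloxy)-3-(3-methylbut-2-enyl)phenyl]-5,7-bis(trimethylsilyloxy)chromen-4-one | CC(C)=CCc1c(O[Si](C)(C)C(C)(C)C)ccc(-c2coc3cc(O[Si](C)(C)C)cc(O[Si](C)(C)C)c3c2=O)c1O[Si](C)(C)C(C)(C)C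
F4 | step 11 | 3-[2,4-bis(tert-butyldimethylsilyloxy)-3-(3-methylbut-2-enyl)phenyl]-5,7-dihydroxychromen-4-one | CC(C)=CCc1c(O[Si](C)(C)C(C)(C)C)ccc(-c2coc3cc(O)cc(O)c3c2=O)c1O[Si](C)(C)C(C)(C)C
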